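The numbers in the tables were generated by integration with constants of no real substance; scatter was added.

In a one-step world, first order in starting material, the share left shrinks by the same factor in every equal stretch of time, so one number draws the whole curve. You can test that on the flask asked about, whose early course is the grey run, beside the red run made earlier.

| setting | grey | red | flask |
|---|---|---|---|
| starting material | 0.050 M | 0.10 M | 0.050 M |
| second substrate | 0.090 M | 0.090 M | 0.0900 M |
| free enzyme | 5 µM | 5 µM | 5.0 µM |
| remark | the very flask that is asked about, followed so far | run made earlier |  |
| time |  |  | 3.0 h |

| run | time / min | target / % | starting material / % |
|---|---|---|---|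
| grey | 12.0 | 5.8 | 94.6 |
| grey | 30.0 | 13.3 | 88.2 |
| grey | 60.0 | 22.4 | 80.4 |
| grey | 90.0 | 29.7 | 70.4 |
| red | 10.0 | 2.9 | 96.9 |
| red | 25.0 | 8.7 | 91.7 |
| red | 50.0 | 14.5 | 86.7 |
| red | 120 | 31.7 | 69.7 |

(standard deviation of a reading: 1 percentage point)



* amount of target in the flask at 3.0 h, in percent of the starting material charged
* amount of starting material in the flask at 3.0 h, in percent of the starting material charged
* concentration of first product at 3.0 h, in M

Start with the slope. To 30.0 min, the logarithm of the fall in starting material, divided by the time, gives 0.00419 /min. From there to 90.0 min the same reading gives 0.00376 /min, and this later value is the fractional rate, an apparent first-order constant, that you carry forward. It is lower than the first value, so the curve bends gently, though the scatter blurs this. The red run, with twice the starting material, averages 0.00285 /min to its reading at 50.0 min, against 0.00364 /min for the grey run to 60.0 min, so in these readings the fractional rate is lower at the larger charge.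

Next comes the crossing, where target equals starting material. The enzyme charge is tiny beside the starting material, so target is simply what starting material has lost. Held at the carried value, the fractional rate puts the crossing at 3.02 h. Starting material is the limiting reagent, so the ceiling is its full charge. My own reckoning leaves 50.2% of it at 3.0 h, with first product near 0.0249 M.

The forecast sits higher on starting material than my reckoning, at 56% (49% to 62%), with 44% target and 0.022 M first product, reading the grey run as “slowing somewhat faster than depletion alone predicts”.

The flask gives 46.2% target, 53.8% starting material and 0.0231 M first product.

    starting material + free enzyme ⇌ first complex (K = 12.0 /M, k = 16000 /M/s)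
    first complex → loaded enzyme + first product (k = 2.60 /s)
    second substrate + loaded enzyme ⇌ second complex (K = 67.0 /M, k = 420 /M/s)
    second complex → free enzyme + target (k = 6.50 /s)
    2 free enzyme → spent catalyst (k = 40.0 /M/s)

Between 1.50 h and 3.00 h this flask's fractional rate averages 0.00284 /min, below the carried 0.00376 /min, and at the asked time starting material still stands above target. Now take the neighbouring flask, the same recipe with 0.020 M starting material. Run the carried 0.00376 /min over its 3.0 h and you leave 50.9%, which means 0.00982 M of first product. That neighbouring flask holds 52.0% of its charged starting material and 0.00960 M first product.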